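All runs were computed for an exercise, noise included.

The ratio of left-handed to right-handed product is what I carry through this flask, and its zero point is a ratio of one, the mirror-image case of a catalyst without a preference.

| flask | left-handed substrate | right-handed substrate | reagent | free catalyst | racemization catalyst | added ligand | remark | time |
|---|---|---|---|---|---|---|---|---|
| north | 0.42 M | 0.42 M | 0.924 M | 37 mM | 4.2 mM | 6.7 mM | run made earlier |  |
| south-east | 0.42 M | 0.42 M | 0.924 M | 37 mM | 4.2 mM | 11 mM | run made earlier |  |
| flask | 0.42 M | 0.42 M | 0.924 M | 37 mM | 4.2 mM | 4.8 mM |  | 8.0 min |

| run | time / min | left-handed substrate / % | right-handed substrate / % | left-handed product / % |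
|---|---|---|---|---|
| north | 2.50 | 45.3 | 43.5 | 6.5 |
| north | 5.00 | 40.4 | 41.8 | 11.8 |
| north | 8.00 | 38.1 | 38.1 | 15.5 |
| north | 10.0 | 35.5 | 35.5 | 18.8 |
| south-east | 2.50 | 44.4 | 44.9 | 6.4 |
| south-east | 5.00 | 40.8 | 42.0 | 12.3 |
| south-east | 8.00 | 37.6 | 38.6 | 15.1 |
| south-east | 10.0 | 35.7 | 36.4 | 17.1 |

(readings scatter by 0.5 percentage points)

- part of the left-handed substrate and right-handed substrate charged together that has reacted at 8.0 min
- excess of left-handed product over right-handed product in the product at 8.0 min
- excess of right-handed substrate over left-handed substrate among what is left of the two at 8.0 min

- free catalyst is single-handed; left-handed substrate and right-handed substrate are mirror images of each other, charged as a racemate, each of them at the stated concentration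
- an excess is below zero if the other one leads

Right-handed product isn't read, so I take it as what the balance leaves at 8.00 min: 8.30 % in the north run and 8.70 % in the south-east run. I call s the left-handed product over the right-handed product, both runs pooled at that time; this is the selectivity factor. It reads 1.80, and it is rough, because each right-handed figure stacks the scatter of several readings.

I build the flask up in steps. With the main step and nothing else, the left-handed substrate goes faster, so the right-handed substrate would lead by the product difference, 6.8 percentage points. Now I add racemization. The runs show a mean lead of 0.5 points, far smaller. So the two substrates stay nearly level, and I expect s to hold through the run and with other amounts of free catalyst.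

Last comes the added ligand. Both runs show a conversion near 23.8 % despite their different ligand charges, and this flask has less ligand than either. I commit to that conversion, to a substrate excess near zero, and to a product excess of (s−1)/(s+1) = 28.6 %.

The forecast gives 24 %, 29 % and 0.5 %, on the ground that “racemization keeps pace”.

The flask gives 24.2 %, 32.2 % and 0.0808 %, so the forecast holds on each.

    left-handed substrate + racemization catalyst ⇌ right-handed substrate + racemization catalyst, rate k1*[racemization catalyst]*[left-handed substrate] forward; the back reaction follows from the equilibrium constant (k = 258 /M/s)
    2 racemization catalyst → spent catalyst (k = 1.69 /M/s)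
    reagent + free catalyst + left-handed substrate → free catalyst + left-handed product (k = 0.274 /M²/s)
    reagent + free catalyst + right-handed substrate → free catalyst + right-handed product (k = 0.140 /M²/s)
    racemization catalyst + added ligand ⇌ idle complex, settled at all times (K = 8800 /M)
    reagent ⇌ dormant form (K = 11.0, k = 0.147 /s)

In this flask, s splits the 24.2 % into 8.64 % of right-handed product, and the flask holds 8.19 % at 8.00 min. The neighbour flask takes 0.15 M of free catalyst instead of 37 mM. It reaches 56.0 %, further than this flask. The same s splits that into 20.0 % of right-handed product, and the neighbour flask holds 19.1 %. Its product excess is 31.9 %, level with this flask. In the neighbour flask the right-handed substrate stands at 22.0 %, with a substrate excess of 0.199 %.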